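If each X taken up by Q frees one Z, and L holds 3 of them, then at level lg(L/Q) = lg B − 3p. Here lg is the logarithm to base ten, p = lg(Z/X), and B is the overall equilibrium constant from Q to L.

all flasks: Q 0.020 M
- ash: X 0.020 M; Z 0.060 M; run made earlier
- flask: X 0.0200 M; Z 0.0400 M; time 30 h

ash run (percent of the Q charged)

| time / h | Q / % | L / % |
|---|---|---|
| 0.417 | 84.3 | 0.6 |
| 1.33 | 68.1 | 2.7 |
| 2.00 | 63.0 | 4.1 |
| 3.00 | 59.1 | 3.8 |
| 5.00 | 56.4 | 3.4 |
| 6.00 | 55.6 | 3.8 |

(scatter of a reading: 0.5 percentage points)

- the reaction counts as stopped when no species that holds the Q changes by six tenths of a point or more over the second half of the time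
- no earlier run changes the charge of Z; that part of a forecast is a guess

* the state of affairs at 30 h: stopped, and by what, or still going (forward and back rates have come level / all of Q has reacted / it is still moving / X has run out first)
* conversion of Q at 30 h
* amount of L at 30 h, in percent of the Q charged

We call G = lg(L/Q) the gauge. The last ash reading gives

G = −1.17.

Q moved 0.8 percentage points between the last two ash readings, against a scatter of 0.5 points, so we take the asked flask as level at 30 h.

At the last ash reading 40.6 % of the charge is neither Q nor L. We assign it to unseen forms with one and two exchanged, and guess an equal split. Then the mean uptake per Q, n (the formation function), and the ash balance are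

n = 0.723, X = 0.00554 M, Z = 0.0745 M.

At that n, the asked flask has the same X but Z = 0.0545 M. So p lies lower by

g = 0.136.

Holding n is the weak link, since a lower p means more uptake, and uptake raises p again. With V the variance of the exchanged number over the forms and Q₀ the Q charged, the gap shrinks by a factor F:

V = 0.834
F = 1 + V(Q₀/Z + Q₀/X) = 4.32
d = g/F = 0.0315

So, for the asked flask, G = −1.07. Since lg Q falls by nd, Q = 52.8 %. That is conversion 47.2 % and L 4.49 %.

The forecast, saying “Thirty hours is ample to settle.”, reads: forward and back rates have come level; conversion 50 %; L 5 %.

The flask gives: forward and back rates have come level; conversion 47.9 %; L 3.56 %. Of its X 12 % stays, less than the 52 % of its Q. At 30.0 h its gauge stands at −1.17, with p = 1.38.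

    Q + X ⇌ Z + J (K = 5.30, k = 0.380 /M/min)
    J + X ⇌ Z + D (K = 67.0, k = 0.850 /M/min)
    D + X ⇌ Z + L (K = 2.60, k = 1.80 /M/min)
    L + X ⇌ Z + E (K = 0.660, k = 0.320 /M/min)

With 0.0080 M of Q, the neighbour flask stands at p = 0.977 at 30.0 h. Taken from the asked flask, the rule then gives G = 0.0325, so L/Q = 1.08. Computed, that flask holds L 16.1 % and Q 15.6 %.

The runs come from a simulation with constants of no real substance, and the scatter is random.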